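Ring B (the benzene ring C3a–C7a of the benzofuran) is taken apart. Furan ring A stays intact and already carries the C2 aryl group and a masked C3 aldehyde. Ring B suits this because its OMe sits on C7, ortho to the fusion carbon C7a that bears O1, and its only carbon substituent is on C5. A furan-2-yl(methoxy)carbene Cr(CO)5 complex delivers C7, a terminal alkyne delivers C6 and C5, and a CO ligand delivers C4. One Dötz benzannulation therefore forges C7–C6, C5–C4 and C4–C3a and closes the ring. The unwanted C4 hydroxyl is removed later via its triflate. The precursor is a 5-aryl-4-(dimethoxymethyl)furan with the carbene at C2.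

Key step: step 8

Remark on the chemistry: the target has no stereocentre and no configured double bond, so no step has to control configuration. Ar = 3-methoxy-4,5-bis(methoxymethoxy)phenyl. Benzofuran numbering is O1, C2, C3, C3a, C4 to C7, C7a. Furan C2, C3, C4, C5 of the carbene complex become C7a, C3a, C3, C2.

Step 1
Reactants: 1 5-bromo-2-hydroxy-3-methoxybenzaldehyde
Product: 3 5-bromo-3-methoxybenzene-1,2-diol, via aryl formate 2 (not isolated)
Conditions: 30% aq H2O2, NaOH, H2O/THF, 0 °C to rt; then aq HCl
Reagents that add atoms: hydrogen peroxide, OO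
Why: Dakin oxidation: hydroperoxide adds to the aldehyde of the ortho-hydroxybenzaldehyde, the electron-rich aryl group migrates to oxygen and formate 2 is saponified in the same flask, while the aryl bromide and the methyl ether are untouched.

Step 2
Reactants: 3 5-bromo-3-methoxybenzene-1,2-diol
Product: 4 5-bromo-1-methoxy-2,3-bis(methoxymethoxy)benzene
Conditions: MOMCl, iPr2NEt, CH2Cl2, 0 °C to rt
Reagents that add atoms: chloromethyl methyl ether, COCCl
Why: Double O-alkylation of the catechol with an α-chloro ether under amine base (MOM ether formation) masks both acidic OH groups with ethers that tolerate organolithium, organozinc, palladium and chromium chemistry and are cleaved by acid at the end.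

Step 3
Reactants: 5 3-furaldehyde
Product: 6 3-(dimethoxymethyl)furan
Conditions: HC(OMe)3, p-TsOH·H2O (cat.), MeOH, rt; distillation from a trace of Et3N
Reagents that add atoms: trimethyl orthoformate, COC(OC)OC
Why: Acid-catalysed acetalisation, driven by the orthoester as water scavenger, turns the aldehyde into a base-stable group that also serves as the directing group of step 4.

Step 4
Reactants: 6 3-(dimethoxymethyl)furan; 4 5-bromo-1-methoxy-2,3-bis(methoxymethoxy)benzene
Product: 9 2-Ar-3-(dimethoxymethyl)furan, via 2-furyllithium 7 (not isolated), via 2-furylzinc chloride 8 (not isolated)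
Conditions: 6 (1.3 equiv), n-BuLi, Et2O, −78 to 0 °C; ZnCl2 in THF, 0 °C to rt; then 4, Pd(OAc)2 (cat.), SPhos (cat.), THF, 50 °C
Reagents that add atoms: none
Why: Directed α-lithiation followed by Negishi coupling: the acetal oxygen atoms bind lithium and acidify the neighbouring α-position, so deprotonation should occur at C2 rather than C5, and the derived furylzinc chloride couples with the electron-rich aryl bromide at zerovalent palladium bearing a bulky biarylphosphine without touching MOM or acetal groups.

Step 5
Reactants: 9 2-Ar-3-(dimethoxymethyl)furan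
Product: 10 5-bromo-2-Ar-3-(dimethoxymethyl)furan
Conditions: NBS (1.0 equiv), DMF, −20 to 0 °C, dark; used without delay
Reagents that add atoms: N-bromosuccinimide, O=C1CCC(=O)N1Br
Why: Electrophilic aromatic bromination: the free α-position C5 of a 2-arylfuran is the most nucleophilic and least hindered carbon, whereas both open positions of the aryl ring are flanked by two substituents, so one equivalent of NBS in a polar solvent in the cold should stop at the 5-bromide and leave the acetals alone.

Step 6
Reactants: 10 5-bromo-2-Ar-3-(dimethoxymethyl)furan; 11 chromium hexacarbonyl, Cr(CO)6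
Product: 14 pentacarbonyl{[5-Ar-4-(dimethoxymethyl)furan-2-yl](methoxy)carbene}chromium, via C5-lithiated furan 12 (not isolated), via lithium acyl(pentacarbonyl)chromate 13 (not isolated)
Conditions: n-BuLi, THF, −78 °C; Cr(CO)6, −78 °C to rt; solvent switch; MeOTf, CH2Cl2, 0 °C; Et3N-deactivated silica under Ar
Reagents that add atoms: methyl trifluoromethanesulfonate, COS(=O)(=O)C(F)(F)F
Why: Fischer carbene synthesis: bromine–lithium exchange at −78 °C outruns any MOM-directed ortho-lithiation and fixes the metal on the furan α-carbon, the furyllithium adds to a CO ligand of Cr(CO)6, and the hard acylate oxygen of 13 is methylated by MeOTf far faster than any ether oxygen.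

Step 7
Reactants: 15 pent-4-yn-1-ol
Product: 16 tert-butyldimethyl(pent-4-ynyloxy)silane
Conditions: TBSCl, imidazole, CH2Cl2, rt
Reagents that add atoms: tert-butyldimethylsilyl chloride, CC(C)(C)[Si](C)(C)Cl
Why: Imidazole-promoted silylation of a primary alcohol keeps a free OH away from the electrophilic carbene carbon and gives an ether that lasts until the final acid treatment.

Step 8
Reactants: 14 pentacarbonyl{[5-Ar-4-(dimethoxymethyl)furan-2-yl](methoxy)carbene}chromium; 16 tert-butyldimethyl(pent-4-ynyloxy)silane
Product: 18 2-Ar-3-(dimethoxymethyl)-7-methoxy-5-[3-(tert-butyldimethylsilyloxy)propyl]benzofuran-4-ol, via Cr(CO)3 arene complex 17 (not isolated)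
Conditions: 16 (2 equiv), degassed THF (0.1 M), 55 °C, Ar; then brief air exposure, Et2O, rt, filtration through Celite
Reagents that add atoms: none
Why: This is a Dötz benzannulation, a reaction type established for 2-furyl(methoxy)carbene Cr(CO)5 complexes and alkynes: thermal loss of one CO from the zerovalent chromium centre opens a site for 16, the alkyne inserts into the Cr=C bond to give a vinylcarbene, and migration of a CO ligand onto that carbon gives a chromium-bound dienylketene. Ring B closes by 6π-electrocyclisation of this ketene onto furan C3, the only carbon next to the carbene-bearing C2 (the other neighbour is O1), and the cyclohexadienone enolises to the phenol, held at first as Cr(CO)3 complex 17 and released by short contact with air. The selectivity required is the orientation of alkyne insertion, and it is steric: the unsubstituted alkyne terminus bonds to the carbene carbon, so H ends on C6 and the silyloxypropyl chain on C5 beside the CO-derived C4. Phenol formation rather than cyclopentannulation is favoured by the methoxy (not amino) carbene, by THF and by the excess of alkyne. The acetal on furan C4 ends up peri to the new hydroxyl, but the wide exterior angles of the five-membered ring hold the two apart, and acetal, MOM and silyl ethers are inert in this neutral medium. No stereocentre is formed.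

Step 9
Reactants: 18 2-Ar-3-(dimethoxymethyl)-7-methoxy-5-[3-(tert-butyldimethylsilyloxy)propyl]benzofuran-4-ol
Product: 19 2-Ar-3-(dimethoxymethyl)-7-methoxy-5-[3-(tert-butyldimethylsilyloxy)propyl]benzofuran-4-yl trifluoromethanesulfonate
Conditions: Tf2O, pyridine (excess), CH2Cl2, −20 to 0 °C, Ar
Reagents that add atoms: trifluoromethanesulfonic anhydride, O=S(=O)(OS(=O)(=O)C(F)(F)F)C(F)(F)F
Why: O-sulfonylation of the phenol with Tf2O, which is small and reactive enough to reach the hydroxyl between the C5 chain and the C3 acetal, in an excess of pyridine that keeps the medium basic so that acetal, MOM and silyl groups persist.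

Step 10
Reactants: 19 2-Ar-3-(dimethoxymethyl)-7-methoxy-5-[3-(tert-butyldimethylsilyloxy)propyl]benzofuran-4-yl trifluoromethanesulfonate
Product: 20 2-Ar-3-(dimethoxymethyl)-7-methoxy-5-[3-(tert-butyldimethylsilyloxy)propyl]benzofuran
Conditions: Pd(OAc)2 (cat.), dppf (cat.), HCO2H, Et3N (excess over HCO2H), DMF, 75 °C
Reagents that add atoms: none
Why: Palladium-catalysed transfer hydrogenolysis of an aryl triflate: zerovalent palladium formed in situ adds oxidatively to the C4–O bond, formate displaces triflate and loses CO2 to give an arylpalladium hydride, and reductive elimination leaves C4–H, with the excess of Et3N shielding the acid-labile groups.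

Step 11
Reactants: 20 2-Ar-3-(dimethoxymethyl)-7-methoxy-5-[3-(tert-butyldimethylsilyloxy)propyl]benzofuran
Product: 21 Mururin C, 2-(3,4-dihydroxy-5-methoxyphenyl)-5-(3-hydroxypropyl)-7-methoxybenzofuran-3-carbaldehyde
Conditions: 2 M aq HCl, MeOH/THF, 45 °C, Ar
Reagents that add atoms: water, O
Why: Acid hydrolysis of O,O-acetals and of a primary silyl ether: the dimethyl acetal, both MOM ethers and the TBS ether are cleaved by the same dilute acid, the 2-aryl-3-formylbenzofuran tolerates it, methanol scavenges the formaldehyde released, and exclusion of air protects the catechol.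

Compound list
1 | 5-bromo-2-hydroxy-3-methoxybenzaldehyde | COc1cc(Br)cc(C=O)c1O | starting material
2 | 5-bromo-2-hydroxy-3-methoxyphenyl formate | COc1cc(Br)cc(OC=O)c1O | intermediate
3 | 5-bromo-3-methoxybenzene-1,2-diol | COc1cc(Br)cc(O)c1O | intermediate
4 | 5-bromo-1-methoxy-2,3-bis(methoxymethoxy)benzene | COc1cc(Br)cc(OCOC)c1OCOC | intermediate
5 | 3-furaldehyde | O=Cc1ccoc1 | starting material
6 | 3-(dimethoxymethyl)furan | COC(OC)c1ccoc1 | intermediate
7 | [3-(dimethoxymethyl)furan-2-yl]lithium | [Li]c1occc1C(OC)OC | intermediate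
8 | chloro[3-(dimethoxymethyl)furan-2-yl]zinc | Cl[Zn]c1occc1C(OC)OC | intermediate
9 | 3-(dimethoxymethyl)-2-[3-methoxy-4,5-bis(methoxymethoxy)phenyl]furan | COC(OC)c1ccoc1-c1cc(OC)c(OCOC)c(OCOC)c1 | intermediate
10 | 5-bromo-3-(dimethoxymethyl)-2-[3-methoxy-4,5-bis(methoxymethoxy)phenyl]furan | COC(OC)c1cc(Br)oc1-c1cc(OC)c(OCOC)c(OCOC)c1 | intermediate
11 | chromium hexacarbonyl, Cr(CO)6 | O=C=[Cr](=C=O)(=C=O)(=C=O)(=C=O)=C=O | starting material
12 | {4-(dimethoxymethyl)-5-[3-methoxy-4,5-bis(methoxymethoxy)phenyl]furan-2-yl}lithium | [Li]c1cc(C(OC)OC)c(-c2cc(OC)c(OCOC)c(OCOC)c2)o1 | intermediate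
13 | lithium pentacarbonyl{[4-(dimethoxymethyl)-5-arylfuran-2-yl]carbonyl}chromate | [Li+].[O-]C(=[Cr](=C=O)(=C=O)(=C=O)(=C=O)=C=O)c1cc(C(OC)OC)c(-c2cc(OC)c(OCOC)c(OCOC)c2)o1 | intermediate
14 | pentacarbonyl{[4-(dimethoxymethyl)-5-[3-methoxy-4,5-bis(methoxymethoxy)phenyl]furan-2-yl](methoxy)carbene}chromium | COC(=[Cr](=C=O)(=C=O)(=C=O)(=C=O)=C=O)c1cc(C(OC)OC)c(-c2cc(OC)c(OCOC)c(OCOC)c2)o1 | intermediate
15 | pent-4-yn-1-ol | C#CCCCO | starting material
16 | tert-butyldimethyl(pent-4-ynyloxy)silane | C#CCCCO[Si](C)(C)C(C)(C)C | intermediate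
17 | tricarbonylchromium complex of 18, Cr(CO)3 bound to ring B (the arene–metal bond is written as a dot) | COc1cc(CCCO[Si](C)(C)C(C)(C)C)c(O)c2c(C(OC)OC)c(-c3cc(OC)c(OCOC)c(OCOC)c3)oc12.O=C=[Cr](=C=O)=C=O | intermediate
18 | 3-(dimethoxymethyl)-7-methoxy-2-[3-methoxy-4,5-bis(methoxymethoxy)phenyl]-5-[3-(tert-butyldimethylsilyloxy)propyl]benzofuran-4-ol | COc1cc(CCCO[Si](C)(C)C(C)(C)C)c(O)c2c(C(OC)OC)c(-c3cc(OC)c(OCOC)c(OCOC)c3)oc12 | intermediate
19 | C4 trifluoromethanesulfonate of 18 | COc1cc(CCCO[Si](C)(C)C(C)(C)C)c(OS(=O)(=O)C(F)(F)F)c2c(C(OC)OC)c(-c3cc(OC)c(OCOC)c(OCOC)c3)oc12 | intermediate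
20 | 3-(dimethoxymethyl)-7-methoxy-2-[3-methoxy-4,5-bis(methoxymethoxy)phenyl]-5-[3-(tert-butyldimethylsilyloxy)propyl]benzofuran | COc1cc(CCCO[Si](C)(C)C(C)(C)C)cc2c(C(OC)OC)c(-c3cc(OC)c(OCOC)c(OCOC)c3)oc12 | intermediate
21 | Mururin C, 2-(3,4-dihydroxy-5-methoxyphenyl)-5-(3-hydroxypropyl)-7-methoxybenzofuran-3-carbaldehyde | COc1cc(-c2oc3c(OC)cc(CCCO)cc3c2C=O)cc(O)c1O | target

Total step count: 11.
Longest linear sequence: 9 steps, from 1 through steps 1, 2, 4, 5, 6, 8, 9, 10 and 11.

Steps most likely to fail

Risk 1, step 8. CO insertion and ring closure onto the substituted furan may be outrun by alkyne oligomerisation or cyclopentannulation, and the electron-rich phenol may be oxidised while chromium is being removed.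
- **Scope:** the fallback sets out from 4 and comes back at 21. It builds ring A last instead of ring B.
- **Arylalkyne:** Sonogashira coupling of 4 with trimethylsilylacetylene (PdCl2(PPh3)2, CuI, Et3N, 70 °C) should give {[3-methoxy-4,5-bis(methoxymethoxy)phenyl]ethynyl}trimethylsilane F1. K2CO3 in MeOH then gives 5-ethynyl-1-methoxy-2,3-bis(methoxymethoxy)benzene F2.
- **Iodophenol:** purchased dihydroconiferyl alcohol is iodinated ortho to its phenol (I2, KI, aq NaHCO3) to give 4-(3-hydroxypropyl)-2-iodo-6-methoxyphenol F3.
- **Benzofuran:** Sonogashira coupling of F2 with F3, followed in the same flask by 5-endo-dig attack of the phenol oxygen on the alkyne (PdCl2(PPh3)2, CuI, Et3N, DMF, 60 °C), should give 3-(2-Ar-7-methoxybenzofuran-5-yl)propan-1-ol F4.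
- **C3 aldehyde:** NBS in MeCN at 0 °C should brominate C3 to give 3-(2-Ar-3-bromo-7-methoxybenzofuran-5-yl)propan-1-ol F5. n-BuLi (2.2 equiv, THF, −78 °C) followed by DMF should then give 2-Ar-5-(3-hydroxypropyl)-7-methoxybenzofuran-3-carbaldehyde F6.
- **Return:** F6 loses both MOM groups under the conditions of step 11 to give 21.

Risk 2, step 10. Oxidative addition of zerovalent palladium into an electron-rich triflate wedged between the C5 chain and the peri acetal may be slow, so that S–O cleavage back to the phenol takes over.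
- **Scope:** the fallback sets out from 18 and comes back at 20, bypassing 19.
- **Sequence:** 18 is O-heteroarylated with 5-chloro-1-phenyl-1H-tetrazole (K2CO3, DMF, 60 °C, Ar) to give the C4 1-phenyl-1H-tetrazol-5-yl ether of 18 F7. Its aryl C–O bond is then hydrogenolysed heterogeneously (H2, Pd/C, EtOAc/EtOH, rt to 40 °C) to give 20. The tetrasubstituted furan double bond, the acetals and the silyl ether should not be affected.

Risk 3, step 4. Deprotonation of 6 may be shared between C2 and C5. The ortho-substituted furylzinc reagent may also transfer too slowly to the arylpalladium species derived from an electron-rich bromide, so that protodemetallation and homocoupling intervene.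
- **Scope:** the fallback sets out from 4 and comes back at 9. It reverses the polarity and fixes the furan position with a purchased halide.
- **Sequence:** Miyaura borylation of 4 (B2pin2, PdCl2(dppf), KOAc, dioxane, 90 °C) should give 2-Ar-4,4,5,5-tetramethyl-1,3,2-dioxaborolane F8. Suzuki–Miyaura coupling with purchased 2-bromofuran-3-carbaldehyde (PdCl2(dppf), K2CO3, dioxane/H2O, 80 °C) should give 2-Ar-furan-3-carbaldehyde F9.
- **Return:** acetalisation as in step 3, with pyridinium p-toluenesulfonate in place of p-TsOH to spare the MOM ethers, leads to 9.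

Further compounds
F1 | step 8 | {[3-methoxy-4,5-bis(methoxymethoxy)phenyl]ethynyl}trimethylsilane | COc1cc(C#C[Si](C)(C)C)cc(OCOC)c1OCOC
F2 | step 8 | 5-ethynyl-1-methoxy-2,3-bis(methoxymethoxy)benzene | C#Cc1cc(OC)c(OCOC)c(OCOC)c1
F3 | step 8 | 4-(3-hydroxypropyl)-2-iodo-6-methoxyphenol | COc1cc(CCCO)cc(I)c1O
F4 | step 8 | 3-{7-methoxy-2-[3-methoxy-4,5-bis(methoxymethoxy)phenyl]benzofuran-5-yl}propan-1-ol | COc1cc(CCCO)cc2cc(-c3cc(OC)c(OCOC)c(OCOC)c3)oc12
F5 | step 8 | 3-{3-bromo-7-methoxy-2-[3-methoxy-4,5-bis(methoxymethoxy)phenyl]benzofuran-5-yl}propan-1-ol | COc1cc(CCCO)cc2c(Br)c(-c3cc(OC)c(OCOC)c(OCOC)c3)oc12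
F6 | step 8 | 5-(3-hydroxypropyl)-7-methoxy-2-[3-methoxy-4,5-bis(methoxymethoxy)phenyl]benzofuran-3-carbaldehyde | COc1cc(CCCO)cc2c(C=O)c(-c3cc(OC)c(OCOC)c(OCOC)c3)oc12
F7 | step 10 | C4 1-phenyl-1H-tetrazol-5-yl ether of 18 | COc1cc(CCCO[Si](C)(C)C(C)(C)C)c(Oc4nnnn4-c5ccccc5)c2c(C(OC)OC)c(-c3cc(OC)c(OCOC)c(OCOC)c3)oc12
F8 | step 4 | 2-[3-methoxy-4,5-bis(methoxymethoxy)phenyl]-4,4,5,5-tetramethyl-1,3,2-dioxaborolane | COc1cc(B2OC(C)(C)C(C)(C)O2)cc(OCOC)c1OCOC
F9 | step 4 | 2-[3-methoxy-4,5-bis(methoxymethoxy)phenyl]furan-3-carbaldehyde | O=Cc1ccoc1-c1cc(OC)c(OCOC)c(OCOC)c1
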